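## Structural features

The target 9 is a 2,6-disubstituted 1,4-benzoquinone: one six-membered carbocycle with carbonyls at C1 and C4, a methoxy group on C2, hydrogens on C3 and C5, and a tridecyl chain on C6. The chain is joined to the ring through its C1' methylene, carries the acetate of a secondary alcohol at C2' (R), and ends in an unbranched undecyl segment C3'–C13'. C2' is the only stereocentre and has no stereogenic neighbour. Its two carbon substituents, the CH2 leading to the ring and the CH2 leading to the tail, differ only beyond the first atom, so carbonyl reduction or simple carbonyl addition is poorly suited to setting it. The fragile parts are the quinone (reducible, attacked by amines and other nucleophiles, sensitive to base and light) and the C2' acetate, which base can hydrolyse or eliminate because it sits β to the ring. The real difficulty is therefore to create the acetylated dialkyl carbinol stereocentre efficiently and to unveil the quinone only after all basic, nucleophilic or reducing operations are over. The key step exploits the fact that C2' bears one hydrogen, one acyloxy oxygen and two CH2 groups: C2' and its oxygen come from an aldehyde carbonyl, the acetyl group from an acetyl halide, and C3'–C13' from an eleven-carbon terminal olefin, so the O–acetyl bond, the C2'–C3' bond and the stereocentre arise together. The ring oxygen pattern (C1–O next to C2–OMe, chain at C6, C4 still C–H) is that of a 2-alkyl-6-methoxyphenol whose only free para position is C4.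

## Logic of the disconnections

**9 ⇒ 8.** The C4=O bond is removed and the ring is returned to the phenol level. The cut is made here because the quinone is the most fragile function and should appear last. The gain is a stable arene that already holds every carbon, the acetate and the stereocentre. The forward step needs an oxidant that attacks only the para position, works near neutral pH and spares the acetate. In 8 both ortho positions are occupied (OMe and the chain) and the para carbon is flanked by two C–H, so only the para-quinone can form.

**8 ⇒ 7.** No skeletal bond is cut; the phenolic O–H is traced back to an O–acetyl group. A free phenol cannot go through the coupling: it would consume 4, release HBr and close onto the aldehyde as a lactol. An acetate is preferred to a benzyl ether at this oxygen for three reasons.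
- 4, and the HBr it forms with traces of water, cleave benzyl ethers, whereas an aryl acetate can only exchange acetyl for acetyl.
- An ortho ether oxygen sits where it can close a five-membered ring onto the ionisable C2'–Br carbon of 6, and an O-benzyl oxonium would then shed benzyl bromide irreversibly. The ester oxygen of an aryl acetate is far less nucleophilic.
- If K3PO4 removes some of the aryl acetate during the coupling, the result is 8 itself.

The demand on the forward step is to cleave an aryl ester beside an alkyl ester. The large difference in leaving-group ability (phenoxide against alkoxide) makes this possible.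

**7 ⇒ 3 + 4 + 5 (through 6).** The C2'–C3' bond and the acetyl–O bond at C2' are cut. This is the only place where the stereocentre, its oxygen substituent and the long chain can be introduced in one operation from achiral pieces. The 24-carbon compound 7 falls into the aldehyde 3 and two bulk chemicals, 4 and 5, and no stereochemistry has to be stored in any precursor. The forward step demands that 4 add to 3 faster than 3 self-condenses, that 6 not lose HBr toward the conjugated enol ester, that the nickel hydride add to 5 in the linear sense, and that the chiral catalyst control the face of the C2' radical.

**3 ⇒ 2.** The aldehyde carbon C2' is traced back to the internal carbon of an allyl group, which adds one carbon as C=CH2. Arylacetaldehydes do not store well, while the allyl arene is a stable masked form. The forward step must cleave the olefin without oxidising the oxygenated ring, and 3 must be used at once.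

**2 ⇒ 1.** The aryl O–acetyl bond is cut. 1 is a commercial phenol that already carries C1' on the ring, ortho to the hydroxyl, with the methoxy group on the other side. No aromatic substitution has to be planned, and the precursor 3 is reached in two steps. The forward step only needs to acylate a hindered phenol.

## Other disconnections considered

**Alternative 1:** The cut runs through the ring. The arene is opened at two ring bonds (C1–C2 and C3–C4, quinone numbering) into the four-carbon unit (R)-3-[2-(tert-butyldimethylsilyloxy)tridecyl]cyclobut-2-en-1-one A1 and the two-carbon unit methoxyacetylene A2.
- Forward key step: heating A1 with A2 should open the cyclobutenone to a vinylketene, add the alkyne by [2+2], open the new four-membered ring, close the six-membered ring by six-electron electrocyclisation and tautomerise. The product would be 3-methoxy-5-[(2R)-2-(tert-butyldimethylsilyloxy)tridecyl]phenol A3 (benzannulation of the Danheiser type).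
- In favour: the 1,3,5-pattern follows from the mechanism, no catalyst or additive is needed, a silyl ether is indifferent to the conditions, and the phenol emerges free.
- Against: the ring does not need to be built, since an arene with the right oxygen pattern is commercial. A1 needs a separate asymmetric construction of C2', then a ketene cycloaddition and dechlorination. A2 is volatile and must be made and handled cold. The C2' oxygen is carried as a silyl ether that must be exchanged for acetyl at the end. The para carbon to be oxidised in A3 lies between the methoxy group and the chain, a more hindered site than in 8.
- Comparison, structure: the alternative solves ring construction and leaves the stereocentre to an unrelated earlier step. The chosen plan buys the ring and puts its key step on the stereocentre and acetate, which are the real problem.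
- Comparison, mechanism: a thermal pericyclic cascade without metal is more predictable than a radical nickel coupling on a sensitive bromide. On reliability of the key step itself the alternative is the better.
- Comparison, step economy: about eight operations from a C12 aldehyde, plus the preparation of A2, against five.

**Alternative 2:** The aryl–C1' and C2'–C3' bonds are cut around a two-carbon vinylboron linchpin. The pieces are 3-(benzyloxy)-5-methoxyphenyl trifluoromethanesulfonate A4, 4,4,5,5-tetramethyl-2-vinyl-1,3,2-dioxaborolane A5 and undecylmagnesium bromide A6.
- Forward key step: A6 and A5 form a boron ate complex. The aryl–Pd–OTf complex, formed by oxidative addition of A4 to a zerovalent palladium catalyst (Pd(OAc)2 with a chiral ferrocenyl bisphosphine), triggers a 1,2-shift of the undecyl group from boron to carbon. The product would be (R)-2-{1-[3-(benzyloxy)-5-methoxyphenyl]tridecan-2-yl}-4,4,5,5-tetramethyl-1,3,2-dioxaborolane A7.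
- In favour: three simple components, two carbon–carbon bonds and the stereocentre in one catalytic step. In convergence it is the equal of the chosen plan.
- Also in favour: aryl triflates with primary alkyl migrating groups lie inside the usual range of conjunctive coupling, and no intermediate is prone to elimination. In closeness of precedent for the key step it is the better.
- Against: the stereocentre is made as C–B, so oxidation and acetylation must follow, whereas the chosen key step installs the acetate directly. A4 requires statistical mono-benzylation of a symmetrical diphenol and triflation. Ate complexes from Grignard reagents need halide-scavenging additives. After hydrogenolysis, the phenol (R)-1-(3-hydroxy-5-methoxyphenyl)tridecan-2-yl acetate A8 must be oxidised with (KSO3)2NO at a para carbon flanked by two substituents.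
- Comparison, structure: both plans set C2' catalytically from achiral pieces, but the alternative sets it at the wrong heteroatom.
- Comparison, mechanism: a closed-shell metallate shift with stereospecific later oxidation, against an enantioconvergent radical capture.
- Comparison, step economy: seven steps (two to A4, coupling, oxidation, acetylation, hydrogenolysis, quinone formation) against five.

**Alternative 3:** The ring bond between C6 and C1 (quinone numbering) is cut, which unfolds the arene into the open-chain polyketide methyl (R)-9-(tert-butyldimethylsilyloxy)-3,5,7-trioxoicosanoate A9.
- Forward key step: intramolecular aldol attack of C2 of A9 on the C7 ketone, then dehydration and enolisation, should give methyl 2,4-dihydroxy-6-[(2R)-2-(tert-butyldimethylsilyloxy)tridecyl]benzoate A10.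
- In favour: the ring regiochemistry is written into the chain, and the chemistry is metal-free with inexpensive reagents. On reagent cost and on freedom from transition metals it is the better.
- Against, in the key step: A9 is a β-silyloxy ketone flanked by acidic methylenes, so silanol elimination and pyrone formation compete with the aldol closure.
- Against, after the key step: A10 carries an ester carbon that the target lacks, so a carbon–carbon bond made in the key step must be broken again by saponification and decarboxylation. The resulting (R)-5-[2-(tert-butyldimethylsilyloxy)tridecyl]benzene-1,3-diol A11 has two equivalent hydroxyls, so mono-methylation to A3 can only be statistical. Silyl-to-acetyl exchange and oxidation at the hindered para carbon still follow.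
- Comparison, structure: as in alternative 1, the effort goes into a ring that can be bought, and the stereocentre is a fragile passenger.
- Comparison, mechanism: carbonyl condensation under base or buffer, against a catalytic radical coupling under nearly neutral conditions.
- Comparison, step economy: roughly eleven operations against five.

Key step: step 3

Assumption: which antipode of the bis(oxazoline) ligand gives the R acetate cannot be read from the structure of 3, so both antipodes are tried on a small scale and the one giving R (checked on the derived alcohol) is used; 1 is taken to be a commercial compound.

## Route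

Step 1
Reactants: 1 2-allyl-6-methoxyphenol (o-eugenol)
Product: 2 2-allyl-6-methoxyphenyl acetate
Conditions: Ac2O, pyridine, DMAP (cat.), CH2Cl2, 0 °C→rt
Reagents that add atoms: acetic anhydride, CC(=O)OC(C)=O
Why: DMAP-catalysed O-acetylation of a phenol (nucleophilic acyl substitution through the N-acetylpyridinium ion); the allyl group and the aryl methyl ether are inert, and the acetate is the one phenol protecting group that acetyl bromide cannot alter later.

Step 2
Reactants: 2 2-allyl-6-methoxyphenyl acetate
Product: 3 2-(2-acetoxy-3-methoxyphenyl)acetaldehyde
Conditions: O3, CH2Cl2, −78 °C (dye end-point); then PPh3, −78 °C→rt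
Reagents that add atoms: ozone, [O-][O+]=O
Why: Ozonolysis with reductive work-up (Criegee mechanism: cycloaddition, cycloreversion, recombination to the 1,2,4-trioxolane, reduction by PPh3); the isolated terminal olefin reacts far faster with ozone than the acetoxy/methoxy arene, so metering ozone to an indicator end-point should spare the ring. The aldehyde is passed quickly through silica and used at once.

Step 3
Reactants: 3 2-(2-acetoxy-3-methoxyphenyl)acetaldehyde, 4 acetyl bromide, 5 1-undecene
Product: 7 (R)-1-(2-acetoxy-3-methoxyphenyl)tridecan-2-yl acetate, via racemic 1-bromo-2-arylethyl acetate 6 (not isolated)
Conditions: AcBr (1.05 equiv), CH2Cl2, 0 °C→rt; then NiBr2·glyme (10 mol %), chiral bis(oxazoline) L* (12 mol %), 1-undecene (1.5 equiv), (EtO)3SiH, K3PO4·H2O, DMA/i-Pr2O, 0 °C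
Reagents that add atoms: none
Why: Acetyl bromide adds across the carbonyl of 3 (acyl-oxocarbenium bromide ion pair, then collapse) to give racemic 6, which is used as a solution. In the catalytic stage L*Ni(H)Br, formed from NiBr2·glyme, (EtO)3SiH and K3PO4, inserts 5 in the anti-Markovnikov sense to give the primary alkyl complex L*Ni(C11H23)Br. A monovalent nickel species L*NiBr abstracts bromine from either enantiomer of 6 to give a planar α-acetoxyalkyl radical, the chiral divalent alkylnickel captures it to a trivalent dialkylnickel, and reductive elimination forms C2'–C3'. The closest known reaction type is the nickel-catalysed enantioconvergent hydroalkylation of terminal olefins with racemic 1-bromoalkyl esters made in the flask from an aldehyde and an acyl bromide, which gives esters of dialkyl carbinols; 3 is an enolisable arylacetaldehyde member of that class. No ring is closed. The one new stereocentre, C2', is set under catalyst control: both enantiomers of 6 pass through the same radical, and the C2-symmetric ligand on nickel differentiates the acetoxy and CH2Ar substituents of that radical during capture and reductive elimination, the ligand antipode being chosen for R. The step needs linear hydrometalation, secured by the unhindered monosubstituted olefin, and halogen abstraction only at the α-oxygenated C–Br bond, secured because the aryl acetate, aryl methyl ether and alkyl acetate offer no comparably weak bond. The aryl acetate keeps the ortho oxygen from attacking the ionisable C2' carbon and is unchanged by acetyl bromide, and loss of HBr from 6 is limited by forming 6 cold and adding it to the pre-formed catalyst mixture.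

Step 4
Reactants: 7 (R)-1-(2-acetoxy-3-methoxyphenyl)tridecan-2-yl acetate
Product: 8 (R)-1-(2-hydroxy-3-methoxyphenyl)tridecan-2-yl acetate
Conditions: pyrrolidine (3 equiv), MeCN, 0 °C→rt
Reagents that add atoms: none
Why: Chemoselective aminolysis of an aryl ester: the aryl acetate is an activated ester with a phenoxide leaving group and should be cleaved by pyrrolidine at room temperature, while the secondary alkyl acetate, with a much poorer alkoxide leaving group, should not react; C2' is not involved.

Step 5
Reactants: 8 (R)-1-(2-hydroxy-3-methoxyphenyl)tridecan-2-yl acetate
Product: 9 (R)-1-(5-methoxy-3,6-dioxocyclohexa-1,4-dien-1-yl)tridecan-2-yl acetate (the target, 2-[(2R)-2-acetoxytridecyl]-6-methoxy-1,4-benzoquinone)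
Conditions: (KSO3)2NO (2.5 equiv), aq. KH2PO4, acetone/H2O, rt
Reagents that add atoms: potassium nitrosodisulfonate (Fremy's salt), [K+].[K+].[O]N(S(=O)(=O)[O-])S(=O)(=O)[O-]
Why: Teuber oxidation: one nitrosodisulfonate radical removes the phenolic hydrogen, a second couples at the free para carbon C4, and loss of imidodisulfonate gives the para-quinone; both ortho positions are blocked, so no ortho-quinone can form, and the buffered near-neutral medium should leave the acetate and C2' untouched.

## Compound list

1 | 2-allyl-6-methoxyphenol (o-eugenol) | C=CCc1cccc(OC)c1O | starting material
2 | 2-allyl-6-methoxyphenyl acetate | C=CCc1cccc(OC)c1OC(C)=O | intermediate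
3 | 2-(2-acetoxy-3-methoxyphenyl)acetaldehyde | O=CCc1cccc(OC)c1OC(C)=O | intermediate
4 | acetyl bromide | CC(Br)=O | starting material
5 | 1-undecene | C=CCCCCCCCCC | starting material
6 | rac-1-bromo-2-(2-acetoxy-3-methoxyphenyl)ethyl acetate | CC(=O)OC(Br)Cc1cccc(OC)c1OC(C)=O | intermediate
7 | (R)-1-(2-acetoxy-3-methoxyphenyl)tridecan-2-yl acetate | CCCCCCCCCCC[C@H](Cc1cccc(OC)c1OC(C)=O)OC(C)=O | intermediate
8 | (R)-1-(2-hydroxy-3-methoxyphenyl)tridecan-2-yl acetate | CCCCCCCCCCC[C@H](Cc1cccc(OC)c1O)OC(C)=O | intermediate
9 | (R)-1-(5-methoxy-3,6-dioxocyclohexa-1,4-dien-1-yl)tridecan-2-yl acetate | CCCCCCCCCCC[C@H](CC1=CC(=O)C=C(OC)C1=O)OC(C)=O | target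

## Step count and risk

Total step count: 5. Longest linear sequence: 5 steps (1 → 2 → 3 → 7 → 8 → 9); 4 and 5 enter at step 3.

**Step 3 (key step).**
- What may go wrong: loss of HBr from 6 toward the conjugated enol acetate, because the C1' hydrogens are activated by both the ring and the C–Br carbon and K3PO4 is present. Self-condensation of 3 before acetyl bromide has added is a second hazard. Facial discrimination may also be insufficient, since the CH2Ar substituent of the radical differs from the simple alkyl groups typical of this coupling.
- Fallback (sets out from 1, returns at 8): the stereocentre is taken from a resolved epoxide and the chain is attached by a cuprate, with no bromide or radical involved.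
  - O-benzylation of 1 (BnBr, K2CO3, DMF) would give 1-allyl-2-(benzyloxy)-3-methoxybenzene F1.
  - Epoxidation (mCPBA, NaHCO3, CH2Cl2) would give racemic 2-[2-(benzyloxy)-3-methoxybenzyl]oxirane F2.
  - Hydrolytic kinetic resolution (Jacobsen type) with the chiral (salen)Co(OAc) complex of trivalent cobalt and 0.55 equiv of water should leave (S)-2-[2-(benzyloxy)-3-methoxybenzyl]oxirane F3. The catalyst antipode is the one that hydrolyses the R epoxide, expected to be the (S,S) complex by the usual sense of this resolution.
  - Opening at the terminal carbon with decylmagnesium bromide and catalytic CuI (THF, −30 °C) should give (R)-1-[2-(benzyloxy)-3-methoxyphenyl]tridecan-2-ol F4. The stereocentre is untouched; only the descriptor changes.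
  - Acetylation (Ac2O, pyridine, DMAP) gives (R)-1-[2-(benzyloxy)-3-methoxyphenyl]tridecan-2-yl acetate F5, and hydrogenolysis (H2, Pd/C, EtOAc) gives 8.
  - A benzyl ether is acceptable in this sequence because no acetyl bromide is used. The price is six operations in place of steps 1–4 and the loss of at least half the material in the resolution.

**Step 2.**
- What may go wrong: over-oxidation of the oxygenated ring if ozone is not stopped at the olefin, and decay of the arylacetaldehyde (aldol self-condensation, air oxidation) during work-up and purification.
- Fallback (sets out from 2, returns at 3): the cleavage is done in two stages with a storable intermediate. Dihydroxylation (OsO4 cat., N-methylmorpholine N-oxide, acetone/H2O) would give racemic 3-(2-acetoxy-3-methoxyphenyl)propane-1,2-diol F6. Glycol cleavage with NaIO4 (THF/H2O, near neutral) then releases 3 immediately before the coupling.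

**Step 4.**
- What may go wrong: the aryl acetate is flanked by two ortho substituents, so its aminolysis may be slow. If the reaction is then forced, cleavage of the secondary acetate begins to compete.
- Fallback (sets out from 7, returns at 9): selectivity is given up and the acetate is put back at the end. Full methanolysis (K2CO3, MeOH) would give 2-[(2R)-2-hydroxytridecyl]-6-methoxyphenol F7. Oxidation with (KSO3)2NO under the conditions of step 5 would give 2-[(2R)-2-hydroxytridecyl]-6-methoxycyclohexa-2,5-diene-1,4-dione F8. Brief acetylation of the secondary alcohol (Ac2O, pyridine, 0 °C) would then give 9.

**Step 5.**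
- What may go wrong: incomplete oxidation, because the lipophilic phenol and the water-soluble radical salt meet poorly while the reagent decays in solution, followed by slow degradation of the quinone during a prolonged reaction.
- Fallback (sets out from 8, returns at 9): a catalytic aerobic oxidation in a homogeneous organic medium, Co(salen) under O2 in DMF at room temperature. The divalent cobalt complex binds dioxygen, abstracts the phenolic hydrogen and delivers oxygen to the para carbon. Both the oxidant and the phase problem are different, and no new intermediate is formed.

## Further compounds

F1 | step 3 | 1-allyl-2-(benzyloxy)-3-methoxybenzene | C=CCc1cccc(OC)c1OCc1ccccc1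
F2 | step 3 | rac-2-[2-(benzyloxy)-3-methoxybenzyl]oxirane | C1OC1Cc1cccc(OC)c1OCc1ccccc1
F3 | step 3 | (S)-2-[2-(benzyloxy)-3-methoxybenzyl]oxirane | C1[C@H](Cc2cccc(OC)c2OCc2ccccc2)O1
F4 | step 3 | (R)-1-[2-(benzyloxy)-3-methoxyphenyl]tridecan-2-ol | CCCCCCCCCCC[C@H](Cc1cccc(OC)c1OCc1ccccc1)O
F5 | step 3 | (R)-1-[2-(benzyloxy)-3-methoxyphenyl]tridecan-2-yl acetate | CCCCCCCCCCC[C@H](Cc1cccc(OC)c1OCc1ccccc1)OC(C)=O
F6 | step 2 | rac-3-(2-acetoxy-3-methoxyphenyl)propane-1,2-diol | CC(=O)Oc1c(CC(O)CO)cccc1OC
F7 | step 4 | 2-[(2R)-2-hydroxytridecyl]-6-methoxyphenol | CCCCCCCCCCC[C@H](Cc1cccc(OC)c1O)O
F8 | step 4 | 2-[(2R)-2-hydroxytridecyl]-6-methoxycyclohexa-2,5-diene-1,4-dione | CCCCCCCCCCC[C@H](CC1=CC(=O)C=C(OC)C1=O)O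
F0 | step 5 | none | none
A1 | alternative 1 | (R)-3-[2-(tert-butyldimethylsilyloxy)tridecyl]cyclobut-2-en-1-one | CCCCCCCCCCC[C@H](CC1=CC(=O)C1)O[Si](C)(C)C(C)(C)C
A2 | alternative 1 | methoxyacetylene | COC#C
A3 | alternative 1 | 3-methoxy-5-[(2R)-2-(tert-butyldimethylsilyloxy)tridecyl]phenol | CCCCCCCCCCC[C@H](Cc1cc(O)cc(OC)c1)O[Si](C)(C)C(C)(C)C
A4 | alternative 2 | 3-(benzyloxy)-5-methoxyphenyl trifluoromethanesulfonate | COc1cc(OCc2ccccc2)cc(OS(=O)(=O)C(F)(F)F)c1
A5 | alternative 2 | 4,4,5,5-tetramethyl-2-vinyl-1,3,2-dioxaborolane | C=CB1OC(C)(C)C(C)(C)O1
A6 | alternative 2 | undecylmagnesium bromide | CCCCCCCCCCC[Mg]Br
A7 | alternative 2 | (R)-2-{1-[3-(benzyloxy)-5-methoxyphenyl]tridecan-2-yl}-4,4,5,5-tetramethyl-1,3,2-dioxaborolane | CCCCCCCCCCC[C@H](Cc1cc(OC)cc(OCc2ccccc2)c1)B1OC(C)(C)C(C)(C)O1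
A8 | alternative 2 | (R)-1-(3-hydroxy-5-methoxyphenyl)tridecan-2-yl acetate | CCCCCCCCCCC[C@H](Cc1cc(O)cc(OC)c1)OC(C)=O
A9 | alternative 3 | methyl (R)-9-(tert-butyldimethylsilyloxy)-3,5,7-trioxoicosanoate | CCCCCCCCCCC[C@H](CC(=O)CC(=O)CC(=O)CC(=O)OC)O[Si](C)(C)C(C)(C)C
A10 | alternative 3 | methyl 2,4-dihydroxy-6-[(2R)-2-(tert-butyldimethylsilyloxy)tridecyl]benzoate | CCCCCCCCCCC[C@H](Cc1cc(O)cc(O)c1C(=O)OC)O[Si](C)(C)C(C)(C)C
A11 | alternative 3 | (R)-5-[2-(tert-butyldimethylsilyloxy)tridecyl]benzene-1,3-diol | CCCCCCCCCCC[C@H](Cc1cc(O)cc(O)c1)O[Si](C)(C)C(C)(C)C
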